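**Numbering.** Atoms follow bicyclo[5.3.0]decane numbering: C1 is the quaternary fusion carbon (methyl), C2 carries the acetate, C3–C4 the epoxide (methyl on C4), then C5, C6, C7 (fusion CH), C8 (side chain), C9 and C10. The side chain is C11(CH3)=C12–C13=C14–C15(CH3)2OH. Compound numbers 1–30 are those of the compound list; 30 is the target.

## Analysis of the target

Target 30 is a diterpenoid acetate on a trans-fused bicyclo[5.3.0]decane: the seven-membered ring is C1–C2–C3–C4–C5–C6–C7 and the five-membered ring is C7–C8–C9–C10–C1. It has six stereocentres, (1S,2S,3S,4R,7S,8R). If the C1 methyl is called β, then the C2 acetoxy group, the epoxide oxygen, H7 and the C8 side chain are all α. The acetate is therefore cis to the epoxide and trans to the angular methyl, the ring fusion is trans, and the side chain is trans to the C7–C6 bond. The sensitive groups are the trisubstituted epoxide (acids, Lewis acids), the tertiary allylic alcohol on an E,E-diene (ionisation, dehydration, hydrogenation, peroxides) and the acetate (hydrides, organometallics, base). The synthesis is hard because C1–C4 are contiguous stereocentres with a quaternary carbon next to a neopentyl carbinol, the 5–7 fusion must be trans, and the C8 centre must be correlated with the ring. The structural feature that the plan uses is that C3–C4 and C6–C7 are skipped across C5, while the C1–C2 bond joins the quaternary carbon to the oxygen-bearing carbon. If C3=C4 and C6=C7 are alkenes, this is the cyclohepta-1,4-diene that a cis-divinylcyclopropane gives on rearrangement. Both alkenes are wanted afterwards: one for the epoxide and one for setting H7.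

## Retrosynthetic reasoning

**Acetate and side chain (30 ⇒ 23).** The C2–O acyl bond is cut last: in diol 29 only the secondary hydroxyl should acylate. The two C15–CH3 bonds and C13=C14 are cut next, leading through dienoate 28 to enal 27. C11=C12 is then cut to give methyl ketone 23, with phosphonoacetate 24 as the two-carbon unit in both olefinations (intermediates 25 and 26). The diene and the tertiary alcohol cannot survive hydrogenation or peroxide chemistry, so they are built after all ring stereocentres are in place.

**Protecting-group relay (23 ⇒ 20).** The C11 carbinol must be oxidised without touching C2–OH. Saturated epoxy alcohol 20 is therefore acetylated (21), desilylated (22) and oxidised. The acetate is only a mask: it is lost in the reduction of 25 and replaced at the end.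

**Ring stereocentres C7, C3, C4 (20 ⇒ 17).** The two C–H bonds at C6 and C7 are removed to give alkene 19; the C2 hydroxyl must deliver hydrogen to its own face to make the fusion trans. The two epoxide C–O bonds are removed to give dienol 18; the same hydroxyl must direct oxygen to C3=C4. Epoxidation comes before hydrogenation because a directed hydrogenation of 18 would also reduce the allylic C3=C4 bond. The C2–O bond of 18 is traced to the C2–B bond of allylic boronate 17, which must be oxidised with retention.

**Key disconnection (17 ⇒ 16).** The C1–C2 bond is cut and C4–C6 is reconnected, giving cis-divinylcyclopropane 16. No other disconnection turns the quaternary centre, the C2 heteroatom and both alkenes into one thermal isomerisation. The forward step has to join C2 to the methyl-bearing carbon of a tetrasubstituted alkene and set C1 and C2.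

**Alkenylboronate (16 ⇒ 12).** The C2–B and C2–H bonds are cut to alkyne 14 and pinacolborane 15; a syn hydroboration guarantees the E geometry that fixes C2. The alkyne carbon C2 is removed to aldehyde 13, which comes from cyclopropylmethanol 12.

**Cyclopropane (12 ⇒ 8 + 9).** The two bonds to the C5 methylene are cut to Z-allylic alcohol 11. A hydroxyl-directed, reagent-controlled methylene transfer must set C4 and C6 as a cis pair with the absolute sense that later presents the correct face of the cyclopentene. C4=C6 is cut to enal 8 and phosphonate 9 (via ester 10); the olefination must be Z-selective so that the two alkenyl arms end up cis on the ring.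

**Five-membered ring and C8 (8 ⇒ 1).** The C1=C7 bond of 8 is an intramolecular aldol condensation of keto aldehyde 7. Its two carbonyl carbons (C1 and C6 of the target) are the epoxide carbons of 5. Epoxide 5 comes from (R)-limonene 1 through 2 and 4: the isopropenyl group is degraded to the silyloxyethyl arm while the ring alkene is masked as its epoxide. C8 is the limonene stereocentre.

## Alternatives that were turned down

**Alternative 1:** The C7=C8 bond of the five-membered ring is disconnected to the achiral dione aldehyde A2, 4-(1-methyl-2,7-dioxocycloheptyl)butanal. In the forward direction a chiral amine forms the enamine of the chain aldehyde. C8 attacks one of the two enantiotopic ring ketones and dehydration gives the bicyclic keto enal A1, with quaternary C1 set.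
- For: C1 is set catalytically from achiral material in very few steps. On early step economy and independence from the chiral pool this is stronger than the chosen route.
- Against: A1 has no C4 methyl and no functionality at C3–C6. The C3=C4 alkene and its methyl would have to be built stepwise from the C2 ketone.
- Against: the target needs H7 and H8 trans. A syn hydrogenation of the tetrasubstituted C7=C8 bond cannot give this, so the fusion centre would depend on an uncontrolled conjugate reduction next to the quaternary carbon.
- Against: the formyl group is one carbon short of the methyl ketone. In addition, 2,2-disubstituted cycloheptane-1,3-diones are prone to retro-Claisen cleavage.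
- Comparison: the chosen key step delivers both alkenes, the C4 methyl and the C2 heteroatom at once, with C8 already in place.

**Alternative 2:** All three C–O bonds of the C2–C4 region are disconnected to the trans-fused C2=C3 alkene A4, which carries H4 and the alkenyl iodide. In the forward direction a dye-sensitised photo-oxygenation (Schenck ene reaction) places oxygen on C2, moves the double bond to C3=C4 and gives hydroperoxide A5. A titanium alkoxide then passes the distal oxygen to the new alkene to give the cis-epoxy alcohol A3.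
- For: three C–O bonds and three stereocentres form in one flask. The regiochemistry is enforced because C1 has no hydrogen, and the syn relation follows from intramolecular delivery.
- For: the alkenyl iodide of A3 allows a one-step cross-coupling to the dienol. This is clearly shorter than the five-step olefination sequence used here.
- Against: no ring or C–C bond is made. The trans-fused skeleton with C1, C7, C8 and an extra, sacrificial C4 centre must come from elsewhere.
- Against: a cis-1,2-disubstituted alkene is the slowest class of ene substrate, and the facial choice at C2 rests only on the C1 methyl.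
- Against: the iodoalkene is light-sensitive and itself has allylic hydrogens.
- Comparison: the chosen route reaches the same syn-epoxy alcohol motif (19) in two reliable operations from groups that the ring-forming step leaves behind, and C2 is fixed by alkene geometry.

**Alternative 3:** The C1–C7 bond is disconnected to the ten-membered epoxy allylsilane A7. In the forward direction a Lewis acid activates the C1–C2 epoxide, C7 attacks tertiary C1 with inversion, and silicon is lost. Both rings form at once in alcohol A6, which has an exocyclic methylene at C8.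
- For: two rings, C1, C7 and the C1/C2 relation are set in one stereospecific step. This is more bond formation per step than the chosen key step, which closes one ring.
- Against: a stereodefined ten-membered ring with a cis epoxide, a defined allylsilane and the C4 centre is a long synthesis in itself.
- Against: the fusion geometry depends on the reacting conformer of the medium ring, and hydride shift or elimination at the tertiary epoxide compete.
- Against: A6 has a saturated C3–C4. Installing the epoxide would need oxidation of the C2 alcohol, dehydrogenation and re-reduction, which erases the C2 centre just made.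
- Against: the methylene must still be converted into the C8 stereocentre with a two-carbon ketone.
- Comparison: the chosen route avoids the medium ring, takes C8 from limonene and forms C3=C4 where the epoxide is needed.

Key step: step 12

Assumption: mCPBA gives both epoxide diastereomers and NaBH4 both C11 epimers; these converge in step 4 and step 18, so 2–6 and 4–22 are carried as mixtures and drawn as one isomer (11S).

## Route

**Step 1**
Reactants: 1 (R)-limonene
Product: 2 (4R)-limonene 1,2-oxide [(4R)-1-methyl-4-(prop-1-en-2-yl)-7-oxabicyclo[4.1.0]heptane]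
Conditions: mCPBA, NaHCO3, CH2Cl2, 0 °C
Reagents that add atoms: 3-chloroperoxybenzoic acid, OOC(=O)c1cccc(Cl)c1
Why: Prilezhaev epoxidation is selective for the more electron-rich trisubstituted ring alkene. The epoxide masks the later 1,6-dicarbonyl unit.

**Step 2**
Reactants: 2 (4R)-limonene 1,2-oxide
Product: 4 (1S)-1-[(4R)-1-methyl-7-oxabicyclo[4.1.0]heptan-4-yl]ethanol, via epoxy ketone 3 (not isolated)
Conditions: O3, CH2Cl2/MeOH, −78 °C; then NaBH4, −78 to 0 °C
Reagents that add atoms: ozone, [O-][O+]=O
Why: Ozonolysis cleaves the only alkene (epoxides are inert to ozone), and reductive work-up with borohydride takes the methyl ketone straight to the carbinol. The α-stereocentre (C8) should not epimerise under these cold conditions.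

**Step 3**
Reactants: 4 epoxy alcohol
Product: 5 tert-butyl(dimethyl){(1S)-1-[(4R)-1-methyl-7-oxabicyclo[4.1.0]heptan-4-yl]ethoxy}silane
Conditions: TBSCl, imidazole, DMF, rt
Reagents that add atoms: tert-butyldimethylsilyl chloride, CC(C)(C)[Si](C)(C)Cl
Why: Standard silylation of a secondary alcohol. The ether must survive base, hydride, zinc carbenoid, peroxide and hydrogenation, and is later removed by fluoride without harm to an epoxide.

**Step 4**
Reactants: 5 epoxy silyl ether
Product: 7 (3R)-3-[(1S)-1-(tert-butyldimethylsilyloxy)ethyl]-6-oxoheptanal, via trans-diol 6 (not isolated)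
Conditions: H5IO6, THF/H2O, 0 °C
Reagents that add atoms: water, O
Why: Periodic acid hydrolyses the epoxide and cleaves the glycol in the same flask (Malaprade cleavage), and both epoxide diastereomers give the same keto aldehyde. Low temperature and short contact time are chosen to spare the secondary silyl ether.

**Step 5**
Reactants: 7 keto aldehyde
Product: 8 (5R)-5-[(1S)-1-(tert-butyldimethylsilyloxy)ethyl]-2-methylcyclopent-1-ene-1-carbaldehyde
Conditions: piperidine (20 mol %), AcOH (20 mol %), toluene, 70 °C
Reagents that add atoms: none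
Why: Enamine-mediated intramolecular aldol condensation (5-enolexo-exo-trig): the aldehyde enamine attacks the methyl ketone and dehydration gives the tetrasubstituted enal. Amine/acid catalysis favours this mode over ketone-enolate closures, and C8 is not enolisable.

**Step 6**
Reactants: 8 enal; 9 methyl 2-[bis(2,2,2-trifluoroethoxy)phosphoryl]propanoate
Product: 10 methyl (2Z)-3-{(5R)-5-[(1S)-1-(tert-butyldimethylsilyloxy)ethyl]-2-methylcyclopent-1-en-1-yl}-2-methylprop-2-enoate
Conditions: KN(SiMe3)2, 18-crown-6, THF, −78 °C
Reagents that add atoms: none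
Why: Still–Gennari olefination. Fast elimination from the kinetic adduct of the electron-poor phosphonate gives the Z-trisubstituted enoate, which places the ester carbon cis to the cyclopentenyl group.

**Step 7**
Reactants: 10 Z-enoate
Product: 11 (2Z)-3-{(5R)-5-[(1S)-1-(tert-butyldimethylsilyloxy)ethyl]-2-methylcyclopent-1-en-1-yl}-2-methylprop-2-en-1-ol
Conditions: iBu2AlH, CH2Cl2, −78 °C
Reagents that add atoms: none
Why: 1,2-Reduction of the enoate to the allylic alcohol by the aluminium hydride, without touching the alkene geometry.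

**Step 8**
Reactants: 11 Z-allylic alcohol
Product: 12 [(1S,2S)-2-{(5R)-5-[(1S)-1-(tert-butyldimethylsilyloxy)ethyl]-2-methylcyclopent-1-en-1-yl}-1-methylcyclopropyl]methanol
Conditions: Zn(CH2I)2·DME (from Et2Zn, CH2I2, DME), (4R,5R)-2-butyl-N,N,N',N'-tetramethyl-1,3,2-dioxaborolane-4,5-dicarboxamide, CH2Cl2, −10 °C to rt
Reagents that add atoms: diiodomethane, ICI
Why: Dioxaborolane-controlled asymmetric Simmons–Smith cyclopropanation. The syn, stereospecific methylene transfer keeps the carbinol carbon cis to the cyclopentenyl group. The (4R,5R) controller, bound to the zinc alkoxide, should deliver CH2 to the face that makes the carbinol-bearing carbon S, the same sense as in its reaction with (E)-cinnamyl alcohol, which sets C4 and C6. The undirected tetrasubstituted ring alkene should react far more slowly.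

**Step 9**
Reactants: 12 cyclopropylmethanol
Product: 13 (1S,2S)-2-{(5R)-5-[(1S)-1-(tert-butyldimethylsilyloxy)ethyl]-2-methylcyclopent-1-en-1-yl}-1-methylcyclopropane-1-carbaldehyde
Conditions: Dess–Martin periodinane, NaHCO3, CH2Cl2, 0 °C
Reagents that add atoms: none
Why: Buffered hypervalent-iodine oxidation of a primary alcohol. The α-carbon is quaternary, so nothing can epimerise. The aldehyde is used at once.

**Step 10**
Reactants: 13 cyclopropanecarbaldehyde
Product: 14 tert-butyl{(1S)-1-[(1R)-2-[(1R,2S)-2-ethynyl-2-methylcyclopropyl]-3-methylcyclopent-2-en-1-yl]ethoxy}dimethylsilane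
Conditions: dimethyl (1-diazo-2-oxopropyl)phosphonate, K2CO3, MeOH, 0 °C to rt
Reagents that add atoms: dimethyl (1-diazo-2-oxopropyl)phosphonate, COP(=O)(OC)C(=[N+]=[N-])C(C)=O
Why: Seyferth–Gilbert homologation with the Ohira–Bestmann reagent converts the aldehyde into the terminal alkyne under mild carbonate conditions that the silyl ether tolerates.

**Step 11**
Reactants: 14 alkyne; 15 pinacolborane
Product: 16 2-[(E)-2-{(1R,2R)-2-[(5R)-5-[(1S)-1-(tert-butyldimethylsilyloxy)ethyl]-2-methylcyclopent-1-en-1-yl]-1-methylcyclopropyl}ethenyl]-4,4,5,5-tetramethyl-1,3,2-dioxaborolane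
Conditions: Cp2Zr(H)Cl (10 mol %), Et3N (10 mol %), CH2Cl2, rt
Reagents that add atoms: none
Why: Zirconium-hydride-catalysed hydroboration of a terminal alkyne is a syn, anti-Markovnikov addition and gives only the E-alkenylboronate. The tetrasubstituted ring alkene does not react.

**Step 12**
Reactants: 16 cis-divinylcyclopropane
Product: 17 2-[(1R,2R,8R)-8-[(1S)-1-(tert-butyldimethylsilyloxy)ethyl]-1,4-dimethylbicyclo[5.3.0]deca-3,6-dien-2-yl]-4,4,5,5-tetramethyl-1,3,2-dioxaborolane
Conditions: toluene (degassed), BHT (trace), 120 °C, sealed tube; crude product used directly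
Reagents that add atoms: none
Why: This is a concerted, suprafacial [3,3] sigmatropic shift that can only pass through the boat-shaped transition state, with the alkenylboronate and the cyclopentene C7=C1 bond both tucked above the cyclopropane; C1–C2 forms while the strained C4–C6 bond breaks, so the isomerisation is irreversible. The closest known reaction type is the thermal rearrangement of cis-1,2-dialkenylcyclopropanes to cyclohepta-1,4-dienes, including cases with a ring-embedded alkene and a boryl-substituted alkene. The seven-membered ring closes by ring expansion of the three-membered ring (C4–C5–C6 plus the two alkene arms), a pericyclic closure onto the existing five-membered ring and not a polar exo or endo cyclisation. C2 is controlled by the E geometry of the boronate: the E substituent points away from the cyclopropane in the boat, so boron ends up cis to C10 and trans to the C1 methyl. C1 is controlled by the cyclopropane configuration set in step 8, which decides which face of the cyclopentene meets C2; this is the face that carries the C8 arm, but the arm projects away from the folded boat. The step therefore needs a pure E-boronate and a cis cyclopropane of the right absolute sense, which steps 11, 6 and 8 secure. The tetrasubstituted alkene must turn its methyl inward, which raises the barrier and is the reason for 120 °C; no cis alkyl C–H is present for a competing homodienyl hydrogen shift. The allylic boronate is not chromatographed.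

**Step 13**
Reactants: 17 allylic boronate
Product: 18 (1S,2R,8R)-8-[(1S)-1-(tert-butyldimethylsilyloxy)ethyl]-1,4-dimethylbicyclo[5.3.0]deca-3,6-dien-2-ol
Conditions: H2O2 (30 %), NaOH (2 M), THF, 0 °C
Reagents that add atoms: hydrogen peroxide, OO
Why: Oxidation of the C–B bond by 1,2-migration of C2 from boron to oxygen goes with retention and without allylic transposition, so the C2 hydroxyl is α.

**Step 14**
Reactants: 18 dienol
Product: 19 (1S,2S,3S,4R,8R)-3,4-epoxy-8-[(1S)-1-(tert-butyldimethylsilyloxy)ethyl]-1,4-dimethylbicyclo[5.3.0]dec-6-en-2-ol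
Conditions: VO(acac)2 (5 mol %), tBuOOH, CH2Cl2, 0 °C
Reagents that add atoms: tert-butyl hydroperoxide, CC(C)(C)OO
Why: Hydroxyl-directed vanadium-catalysed epoxidation: the C2 vanadate delivers oxygen to the allylic C3=C4 bond on the hydroxyl face (syn for cyclohept-2-enols), setting C3 and C4 cis to the oxygen at C2. The homoallylic C6=C7 bond reacts much more slowly.

**Step 15**
Reactants: 19 epoxy alcohol
Product: 20 (1S,2S,3S,4R,7S,8R)-3,4-epoxy-8-[(1S)-1-(tert-butyldimethylsilyloxy)ethyl]-1,4-dimethylbicyclo[5.3.0]decan-2-ol
Conditions: H2 (1 atm), [Ir(cod)(PCy3)(py)]PF6 (10 mol %), CH2Cl2, rt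
Reagents that add atoms: none
Why: Hydroxyl-directed homogeneous hydrogenation: the cationic iridium complex binds the homoallylic C2 hydroxyl and adds hydrogen to the α face of C6=C7. H7 is thereby cis to the hydroxyl and trans to the C1 methyl, giving the trans fusion.

**Step 16**
Reactants: 20 saturated epoxy alcohol
Product: 21 (1S,2S,3S,4R,7S,8R)-3,4-epoxy-8-[(1S)-1-(tert-butyldimethylsilyloxy)ethyl]-1,4-dimethylbicyclo[5.3.0]decan-2-yl acetate
Conditions: Ac2O, pyridine, DMAP (cat.), CH2Cl2, rt
Reagents that add atoms: acetic anhydride, CC(=O)OC(C)=O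
Why: DMAP-catalysed acylation of the hindered secondary alcohol. The acetate masks C2–OH so that only the C11 carbinol is oxidised in step 18.

**Step 17**
Reactants: 21 silyl ether acetate
Product: 22 (1S,2S,3S,4R,7S,8R)-3,4-epoxy-8-[(1S)-1-hydroxyethyl]-1,4-dimethylbicyclo[5.3.0]decan-2-yl acetate
Conditions: Bu4NF, AcOH, THF, 0 °C to rt
Reagents that add atoms: none
Why: Fluoride cleavage of the Si–O bond. Buffering with acetic acid keeps the medium mild enough for the acetate, and the epoxide is inert to fluoride.

**Step 18**
Reactants: 22 hydroxy acetate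
Product: 23 (1S,2S,3S,4R,7S,8R)-8-acetyl-3,4-epoxy-1,4-dimethylbicyclo[5.3.0]decan-2-yl acetate
Conditions: Dess–Martin periodinane, NaHCO3, CH2Cl2, rt
Reagents that add atoms: none
Why: Buffered oxidation of the secondary alcohol gives the methyl ketone and merges the two C11 epimers. C8 already has the more stable configuration, with the acetyl group trans to the C7–C6 bond.

**Step 19**
Reactants: 23 methyl ketone; 24 triethyl phosphonoacetate
Product: 25 ethyl (2E)-3-[(1S,2S,3S,4R,7S,8R)-2-acetoxy-3,4-epoxy-1,4-dimethylbicyclo[5.3.0]decan-8-yl]but-2-enoate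
Conditions: NaH, THF, 0 to 60 °C
Reagents that add atoms: none
Why: Horner–Wadsworth–Emmons olefination of an α-branched methyl ketone. The size difference between the methyl and the ring substituent should favour the E-trisubstituted enoate, and any base-induced equilibration at C8 favours the required trans arrangement.

**Step 20**
Reactants: 25 enoate acetate
Product: 26 (1S,2S,3S,4R,7S,8R)-3,4-epoxy-8-[(2E)-4-hydroxybut-2-en-2-yl]-1,4-dimethylbicyclo[5.3.0]decan-2-ol
Conditions: iBu2AlH (excess), CH2Cl2, −78 °C
Reagents that add atoms: none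
Why: The aluminium hydride reduces the enoate 1,2 to the allylic alcohol and removes the acetate in the same operation. At −78 °C the trisubstituted epoxide should not be opened.

**Step 21**
Reactants: 26 allylic diol
Product: 27 (2E)-3-[(1S,2S,3S,4R,7S,8R)-3,4-epoxy-2-hydroxy-1,4-dimethylbicyclo[5.3.0]decan-8-yl]but-2-enal
Conditions: MnO2, CH2Cl2, rt
Reagents that add atoms: none
Why: MnO2 oxidises only the allylic primary alcohol. The saturated, hindered C2 carbinol is not touched, so no protecting group is needed.

**Step 22**
Reactants: 27 enal; 24 triethyl phosphonoacetate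
Product: 28 ethyl (2E,4E)-5-[(1S,2S,3S,4R,7S,8R)-3,4-epoxy-2-hydroxy-1,4-dimethylbicyclo[5.3.0]decan-8-yl]hexa-2,4-dienoate
Conditions: LiCl, DBU, MeCN, rt
Reagents that add atoms: none
Why: Horner–Wadsworth–Emmons reaction under Masamune–Roush conditions gives the E-alkene from an aldehyde and tolerates the free hydroxyl and the epoxide.

**Step 23**
Reactants: 28 dienoate
Product: 29 (1S,2S,3S,4R,7S,8R)-3,4-epoxy-8-[(2E,4E)-6-hydroxy-6-methylhepta-2,4-dien-2-yl]-1,4-dimethylbicyclo[5.3.0]decan-2-ol
Conditions: MeLi (excess), THF, −78 to 0 °C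
Reagents that add atoms: methyllithium, [Li]C
Why: Double 1,2-addition of the organolithium to the ester gives the dimethyl carbinol; the first equivalent is consumed by the C2 hydroxyl. At low temperature neither conjugate addition nor epoxide opening should compete.

**Step 24**
Reactants: 29 diol
Product: 30 (1S,2S,3S,4R,7S,8R)-3,4-epoxy-8-[(2E,4E)-6-hydroxy-6-methylhepta-2,4-dien-2-yl]-1,4-dimethylbicyclo[5.3.0]decan-2-yl acetate (CNP0265175.2)
Conditions: Ac2O (1.5 equiv), pyridine, DMAP (cat.), CH2Cl2, 0 °C
Reagents that add atoms: acetic anhydride, CC(=O)OC(C)=O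
Why: DMAP-catalysed acetylation distinguishes the secondary C2 hydroxyl from the tertiary allylic C15 hydroxyl, which acylates much more slowly. The basic medium protects the epoxide and the dienol.

## Compound list

1 | (R)-limonene | CC1=CC[C@@H](CC1)C(C)=C | starting material
2 | (4R)-limonene 1,2-oxide | CC12OC1C[C@@H](CC2)C(C)=C | intermediate
3 | (4R)-4-acetyl-1-methyl-7-oxabicyclo[4.1.0]heptane | CC12OC1C[C@@H](CC2)C(C)=O | intermediate
4 | (1S)-1-[(4R)-1-methyl-7-oxabicyclo[4.1.0]heptan-4-yl]ethanol | CC12OC1C[C@@H](CC2)[C@H](C)O | intermediate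
5 | tert-butyl(dimethyl){(1S)-1-[(4R)-1-methyl-7-oxabicyclo[4.1.0]heptan-4-yl]ethoxy}silane | CC12OC1C[C@@H](CC2)[C@H](C)O[Si](C)(C)C(C)(C)C | intermediate
6 | (4R)-4-[(1S)-1-(tert-butyldimethylsilyloxy)ethyl]-1-methylcyclohexane-1,2-diol (trans-diol) | CC1(O)C(O)C[C@@H](CC1)[C@H](C)O[Si](C)(C)C(C)(C)C | intermediate
7 | (3R)-3-[(1S)-1-(tert-butyldimethylsilyloxy)ethyl]-6-oxoheptanal | CC(=O)CC[C@H](CC=O)[C@H](C)O[Si](C)(C)C(C)(C)C | intermediate
8 | (5R)-5-[(1S)-1-(tert-butyldimethylsilyloxy)ethyl]-2-methylcyclopent-1-ene-1-carbaldehyde | O=CC1=C(C)CC[C@H]1[C@H](C)O[Si](C)(C)C(C)(C)C | intermediate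
9 | methyl 2-[bis(2,2,2-trifluoroethoxy)phosphoryl]propanoate | COC(=O)C(C)P(=O)(OCC(F)(F)F)OCC(F)(F)F | starting material
10 | methyl (2Z)-3-{(5R)-5-[(1S)-1-(tert-butyldimethylsilyloxy)ethyl]-2-methylcyclopent-1-en-1-yl}-2-methylprop-2-enoate | COC(=O)/C(C)=C\C1=C(C)CC[C@H]1[C@H](C)O[Si](C)(C)C(C)(C)C | intermediate
11 | (2Z)-3-{(5R)-5-[(1S)-1-(tert-butyldimethylsilyloxy)ethyl]-2-methylcyclopent-1-en-1-yl}-2-methylprop-2-en-1-ol | OC/C(C)=C\C1=C(C)CC[C@H]1[C@H](C)O[Si](C)(C)C(C)(C)C | intermediate
12 | [(1S,2S)-2-{(5R)-5-[(1S)-1-(tert-butyldimethylsilyloxy)ethyl]-2-methylcyclopent-1-en-1-yl}-1-methylcyclopropyl]methanol | OC[C@@]1(C)C[C@H]1C2=C(C)CC[C@H]2[C@H](C)O[Si](C)(C)C(C)(C)C | intermediate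
13 | (1S,2S)-2-{(5R)-5-[(1S)-1-(tert-butyldimethylsilyloxy)ethyl]-2-methylcyclopent-1-en-1-yl}-1-methylcyclopropane-1-carbaldehyde | O=C[C@@]1(C)C[C@H]1C2=C(C)CC[C@H]2[C@H](C)O[Si](C)(C)C(C)(C)C | intermediate
14 | tert-butyl{(1S)-1-[(1R)-2-[(1R,2S)-2-ethynyl-2-methylcyclopropyl]-3-methylcyclopent-2-en-1-yl]ethoxy}dimethylsilane | C#C[C@@]1(C)C[C@H]1C2=C(C)CC[C@H]2[C@H](C)O[Si](C)(C)C(C)(C)C | intermediate
15 | pinacolborane (4,4,5,5-tetramethyl-1,3,2-dioxaborolane) | CC1(C)OBOC1(C)C | starting material
16 | 2-[(E)-2-{(1R,2R)-2-[(5R)-5-[(1S)-1-(tert-butyldimethylsilyloxy)ethyl]-2-methylcyclopent-1-en-1-yl]-1-methylcyclopropyl}ethenyl]-4,4,5,5-tetramethyl-1,3,2-dioxaborolane | CC1(C)OB(OC1(C)C)/C=C/[C@@]2(C)C[C@H]2C3=C(C)CC[C@H]3[C@H](C)O[Si](C)(C)C(C)(C)C | intermediate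
17 | 2-[(1R,2R,8R)-8-[(1S)-1-(tert-butyldimethylsilyloxy)ethyl]-1,4-dimethylbicyclo[5.3.0]deca-3,6-dien-2-yl]-4,4,5,5-tetramethyl-1,3,2-dioxaborolane | CC1(C)OB(OC1(C)C)[C@@H]2C=C(C)CC=C3[C@H]([C@H](C)O[Si](C)(C)C(C)(C)C)CC[C@]23C | intermediate
18 | (1S,2R,8R)-8-[(1S)-1-(tert-butyldimethylsilyloxy)ethyl]-1,4-dimethylbicyclo[5.3.0]deca-3,6-dien-2-ol | O[C@@H]1C=C(C)CC=C2[C@H]([C@H](C)O[Si](C)(C)C(C)(C)C)CC[C@]12C | intermediate
19 | (1S,2S,3S,4R,8R)-3,4-epoxy-8-[(1S)-1-(tert-butyldimethylsilyloxy)ethyl]-1,4-dimethylbicyclo[5.3.0]dec-6-en-2-ol | O[C@@H]1[C@@H]2O[C@]2(C)CC=C3[C@H]([C@H](C)O[Si](C)(C)C(C)(C)C)CC[C@]13C | intermediate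
20 | (1S,2S,3S,4R,7S,8R)-3,4-epoxy-8-[(1S)-1-(tert-butyldimethylsilyloxy)ethyl]-1,4-dimethylbicyclo[5.3.0]decan-2-ol | O[C@@H]1[C@@H]2O[C@]2(C)CC[C@H]2[C@H]([C@H](C)O[Si](C)(C)C(C)(C)C)CC[C@]12C | intermediate
21 | (1S,2S,3S,4R,7S,8R)-3,4-epoxy-8-[(1S)-1-(tert-butyldimethylsilyloxy)ethyl]-1,4-dimethylbicyclo[5.3.0]decan-2-yl acetate | CC(=O)O[C@@H]1[C@@H]2O[C@]2(C)CC[C@H]2[C@H]([C@H](C)O[Si](C)(C)C(C)(C)C)CC[C@]12C | intermediate
22 | (1S,2S,3S,4R,7S,8R)-3,4-epoxy-8-[(1S)-1-hydroxyethyl]-1,4-dimethylbicyclo[5.3.0]decan-2-yl acetate | CC(=O)O[C@@H]1[C@@H]2O[C@]2(C)CC[C@H]2[C@H]([C@H](C)O)CC[C@]12C | intermediate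
23 | (1S,2S,3S,4R,7S,8R)-8-acetyl-3,4-epoxy-1,4-dimethylbicyclo[5.3.0]decan-2-yl acetate | CC(=O)O[C@@H]1[C@@H]2O[C@]2(C)CC[C@H]2[C@H](C(C)=O)CC[C@]12C | intermediate
24 | triethyl phosphonoacetate | CCOC(=O)CP(=O)(OCC)OCC | starting material
25 | ethyl (2E)-3-[(1S,2S,3S,4R,7S,8R)-2-acetoxy-3,4-epoxy-1,4-dimethylbicyclo[5.3.0]decan-8-yl]but-2-enoate | CC(=O)O[C@@H]1[C@@H]2O[C@]2(C)CC[C@H]2[C@H](/C(C)=C/C(=O)OCC)CC[C@]12C | intermediate
26 | (1S,2S,3S,4R,7S,8R)-3,4-epoxy-8-[(2E)-4-hydroxybut-2-en-2-yl]-1,4-dimethylbicyclo[5.3.0]decan-2-ol | O[C@@H]1[C@@H]2O[C@]2(C)CC[C@H]2[C@H](/C(C)=C/CO)CC[C@]12C | intermediate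
27 | (2E)-3-[(1S,2S,3S,4R,7S,8R)-3,4-epoxy-2-hydroxy-1,4-dimethylbicyclo[5.3.0]decan-8-yl]but-2-enal | O[C@@H]1[C@@H]2O[C@]2(C)CC[C@H]2[C@H](/C(C)=C/C=O)CC[C@]12C | intermediate
28 | ethyl (2E,4E)-5-[(1S,2S,3S,4R,7S,8R)-3,4-epoxy-2-hydroxy-1,4-dimethylbicyclo[5.3.0]decan-8-yl]hexa-2,4-dienoate | O[C@@H]1[C@@H]2O[C@]2(C)CC[C@H]2[C@H](/C(C)=C/C=C/C(=O)OCC)CC[C@]12C | intermediate
29 | (1S,2S,3S,4R,7S,8R)-3,4-epoxy-8-[(2E,4E)-6-hydroxy-6-methylhepta-2,4-dien-2-yl]-1,4-dimethylbicyclo[5.3.0]decan-2-ol | O[C@@H]1[C@@H]2O[C@]2(C)CC[C@H]2[C@H](/C(C)=C/C=C/C(C)(C)O)CC[C@]12C | intermediate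
30 | (1S,2S,3S,4R,7S,8R)-3,4-epoxy-8-[(2E,4E)-6-hydroxy-6-methylhepta-2,4-dien-2-yl]-1,4-dimethylbicyclo[5.3.0]decan-2-yl acetate | CC(=O)O[C@@H]1[C@@H]2O[C@]2(C)CC[C@H]2[C@H](/C(C)=C/C=C/C(C)(C)O)CC[C@]12C | target

## Step count and least certain steps

Total: 24 steps. Longest linear sequence: 24 steps (1 to 30); 9, 15 and 24 are bought.

**Step 12 (key step).** The rearrangement may be slow: the tetrasubstituted alkene must turn its methyl inward, and a quaternary centre forms on the face that carries the C8 arm. At the temperature then needed, one-centre epimerisation of the cyclopropane, 1,3-migration of boron, or protodeboronation and oxidation of the allylic boronate could erode the material and the C1/C2 control. Fallback: alkyne 14 is hydrosilylated with HSiMe2(OEt) (Pt2[(CH2=CHSiMe2)2O]3, P(tBu)3) to the (E)-alkenyl(ethoxy)dimethylsilane F1. Its rearrangement can be driven at 150–170 °C because the resulting allylsilane F2 tolerates heat and air. Tamao oxidation (H2O2, KF, KHCO3, THF/MeOH), with retention at C2, returns to dienol 18.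

**Step 8.** The C8 stereocentre may oppose the chiral controller (mismatched pairing) and lower the facial selectivity. The hindered Z-trisubstituted alkene may react slowly, so that methylene transfer to the electron-rich ring alkene starts to compete. Fallback: allylic alcohol 11 is oxidised with MnO2 to the (Z)-enal F3. Acetalisation with diisopropyl tartrate (the enantiomer that steers the carbenoid to the required face; HC(OEt)3, then the tartrate, pyridinium p-toluenesulfonate) gives the dioxolane F4. Acetal-directed Simmons–Smith cyclopropanation (Et2Zn, CH2I2) gives the cyclopropyl acetal F5, whose diastereomers are separable. Mild acid hydrolysis rejoins the route at aldehyde 13.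

**Step 15.** Hydrogen may add slowly or from the wrong face, because the α face of C7 is screened by the silyloxyethyl arm and the β face by the C1 methyl. The catalyst may deactivate before the trisubstituted alkene reacts, and Lewis-acidic iridium hydrides may isomerise the epoxide. Fallback: epoxy alcohol 19 is desilylated with Bu4NF to the unsaturated diol F6. Hydrogenation of F6 with the same iridium complex, now anchored by two α-hydroxyls and free of the bulky silyl group, gives the saturated diol F7. Selective silylation of the less hindered C11 hydroxyl (TBSCl, imidazole) returns to 20.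

**Step 19.** The phosphonate anion may enolise the hindered methyl ketone instead of adding, the acetate may be lost to base, and the E/Z ratio may be modest. Fallback: ketone 23 is treated with CH2=CHMgBr and CeCl3 at −78 °C, which should add to the ketone in preference to the acetate and give the tertiary allylic alcohol F8. Oxidative 1,3-transposition with pyridinium chlorochromate, C5H5NH[CrO3Cl] (Babler–Dauben oxidation), gives the (E)-enal acetate F9. Horner–Wadsworth–Emmons reaction with 24 (LiCl, DBU) gives the dienoate acetate F10. Excess MeLi then cleaves the acetate and builds the carbinol, returning to diol 29.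

**Step 10.** The cis-2-alkenylcyclopropanecarbaldehyde 13 may drift into a 2,5-dihydrooxepine by reversible retro-Claisen rearrangement, and the neopentyl aldehyde may react slowly with the diazophosphonate anion. Fallback: aldehyde 13 is converted directly into E-alkenylboronate 16 by a chromium-mediated olefination of Takai–Utimoto type (CrCl2, Cl2CHB(pin), LiI, THF). This removes alkyne 14 from the route and makes no compound outside the list (F0).

## Further compounds

F1 | step 12 | (E)-alkenyl(ethoxy)dimethylsilane analogue of 16 | CCO[Si](C)(C)/C=C/[C@@]1(C)C[C@H]1C2=C(C)CC[C@H]2[C@H](C)O[Si](C)(C)C(C)(C)C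
F2 | step 12 | C2 allyl(ethoxy)dimethylsilane analogue of 17 | CCO[Si](C)(C)[C@@H]1C=C(C)CC=C2[C@H]([C@H](C)O[Si](C)(C)C(C)(C)C)CC[C@]12C
F3 | step 8 | (2Z)-3-{(5R)-5-[(1S)-1-(tert-butyldimethylsilyloxy)ethyl]-2-methylcyclopent-1-en-1-yl}-2-methylprop-2-enal | O=C/C(C)=C\C1=C(C)CC[C@H]1[C@H](C)O[Si](C)(C)C(C)(C)C
F4 | step 8 | diisopropyl tartrate acetal of F3 (tartrate unit drawn without its configuration here and in F5) | CC(C)OC(=O)C1OC(OC1C(=O)OC(C)C)/C(C)=C\C2=C(C)CC[C@H]2[C@H](C)O[Si](C)(C)C(C)(C)C
F5 | step 8 | diisopropyl tartrate acetal of aldehyde 13 | CC(C)OC(=O)C1OC(OC1C(=O)OC(C)C)[C@@]2(C)C[C@H]2C3=C(C)CC[C@H]3[C@H](C)O[Si](C)(C)C(C)(C)C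
F0 | step 10 | none | none
F6 | step 15 | (1S,2S,3S,4R,8R)-3,4-epoxy-8-[(1S)-1-hydroxyethyl]-1,4-dimethylbicyclo[5.3.0]dec-6-en-2-ol | O[C@@H]1[C@@H]2O[C@]2(C)CC=C3[C@H]([C@H](C)O)CC[C@]13C
F7 | step 15 | (1S,2S,3S,4R,7S,8R)-3,4-epoxy-8-[(1S)-1-hydroxyethyl]-1,4-dimethylbicyclo[5.3.0]decan-2-ol | O[C@@H]1[C@@H]2O[C@]2(C)CC[C@H]2[C@H]([C@H](C)O)CC[C@]12C
F8 | step 19 | (1S,2S,3S,4R,7S,8R)-3,4-epoxy-8-(2-hydroxybut-3-en-2-yl)-1,4-dimethylbicyclo[5.3.0]decan-2-yl acetate | CC(=O)O[C@@H]1[C@@H]2O[C@]2(C)CC[C@H]2[C@H](C(C)(O)C=C)CC[C@]12C
F9 | step 19 | (1S,2S,3S,4R,7S,8R)-3,4-epoxy-1,4-dimethyl-8-[(2E)-4-oxobut-2-en-2-yl]bicyclo[5.3.0]decan-2-yl acetate | CC(=O)O[C@@H]1[C@@H]2O[C@]2(C)CC[C@H]2[C@H](/C(C)=C/C=O)CC[C@]12C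
F10 | step 19 | ethyl (2E,4E)-5-[(1S,2S,3S,4R,7S,8R)-2-acetoxy-3,4-epoxy-1,4-dimethylbicyclo[5.3.0]decan-8-yl]hexa-2,4-dienoate | CC(=O)O[C@@H]1[C@@H]2O[C@]2(C)CC[C@H]2[C@H](/C(C)=C/C=C/C(=O)OCC)CC[C@]12C
A1 | alternative 1 | (1S)-1-methyl-2-oxobicyclo[5.3.0]dec-7-ene-8-carbaldehyde | O=C1CCCCC2=C(C=O)CC[C@]12C
A2 | alternative 1 | 4-(1-methyl-2,7-dioxocycloheptyl)butanal | CC1(CCCC=O)C(=O)CCCCC1=O
A3 | alternative 2 | (1S,2S,3S,4R,7S,8R)-3,4-epoxy-8-[(E)-1-iodoprop-1-en-2-yl]-1,4-dimethylbicyclo[5.3.0]decan-2-ol | O[C@@H]1[C@@H]2O[C@]2(C)CC[C@H]2[C@H](/C(C)=C/I)CC[C@]12C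
A4 | alternative 2 | trans-fused 8-[(E)-1-iodoprop-1-en-2-yl]-1,4-dimethylbicyclo[5.3.0]dec-2-ene with H4 on the α face | C[C@H]1CC[C@H]2[C@H](/C(C)=C/I)CC[C@]2(C)C=C1
A5 | alternative 2 | trans-fused 2α-hydroperoxy-8-[(E)-1-iodoprop-1-en-2-yl]-1,4-dimethylbicyclo[5.3.0]dec-3-ene | OO[C@@H]1C=C(C)CC[C@H]2[C@H](/C(C)=C/I)CC[C@]12C
A6 | alternative 3 | trans-fused 1,4-dimethyl-8-methylidenebicyclo[5.3.0]decan-2-ol | O[C@@H]1C[C@@H](C)CC[C@H]2C(=C)CC[C@]12C
A7 | alternative 3 | cis-1,2-epoxy-1,4-dimethyl-8-(trimethylsilylmethyl)cyclodec-7-ene (target numbering) | C[C@H]1CC/C=C(C[Si](C)(C)C)/CC[C@]2(C)O[C@@H]2C1
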